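Assumption (remark on the chemistry): commercial solanesol is taken as the all-E isomer, "octaprenyl" means (2E,6E,10E,14E,18E,22E,26E)-3,7,11,15,19,23,27,31-octamethyldotriaconta-2,6,10,14,18,22,26,30-octaen-1-yl, and the transient sp3 centres of 2, 3, 10, 12 and 14 are carried as racemates because each is erased before 20.

## Structural features

Menaquinone-8 is a 1,4-naphthoquinone in which an unsubstituted benzo ring (ring A) is fused to a quinone ring (ring B). C2 of ring B carries a methyl group and C3 carries the all-E C40 octaprenyl chain through the allylic carbon C1'. The molecule has no stereocentre; its stereochemical content is seven E trisubstituted alkenes, and the 2'E alkene next to ring B is the one that aromatic allylation chemistry tends to scramble. The eight electron-rich alkenes are sensitive to protic and Lewis acids (cation–olefin cyclisation, hydrohalogenation), to electrophilic oxidants and to radicals. C1' is doubly activated, the quinone is base- and light-sensitive, and hydroquinone-level intermediates are air-sensitive. The real difficulty is therefore the regiodefined C3–C1' bond with intact 2'E geometry, not the naphthoquinone itself. The key step exploits the 1,4-dioxygenation of ring B: with a carboxyl carbon on C2, the C1–C2 bond is the bond of a β-keto ester, so an ester enolate at C2 can close ring B onto an aromatic ester carbonyl at C1 while C3 already holds the chain as an sp3 carbon taken from solanesol. The closure mirrors the biosynthetic ring formation, with one difference: nature expels that carboxyl carbon as CO2 when the chain arrives and adds the methyl later from S-adenosylmethionine, whereas here the carboxyl carbon is kept and reduced to the C2 methyl.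

## Logic of the disconnections

20 to 19: no skeletal bond is cut; the two quinone carbonyls are traced back to two aryl methyl ethers. The quinone would not survive hydride reagents, whereas 19 is a robust arene. The forward step must remove two O-methyl groups oxidatively without touching eight alkenes.

19 to 17 to 16: the C2 methyl is traced to a hydroxymethyl group and then to a methyl ester, so only C–H bonds are exchanged for C–O bonds. The ester is the group the ring closure leaves on C2. The forward deoxygenation must avoid a benzylic cation, because the 2'-alkene sits beside it.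

16 to 15: the two O–CH3 bonds are cut. This protects an air-sensitive naphthalenediol; the forward step must alkylate on oxygen and overcome the hydrogen bond between the C1 hydroxyl and the ester.

15 to 14: the C1–C2 bond is cut and ring B is opened. The bicyclic target core becomes a benzene carrying a keto diester side chain, with the chain already on C3. The forward step must favour the C2 enolate over the more acidic C3 position and must exclude oxygen.

14 to 10 and 11 (through 12 and 13): the C4–C4a bond between the ketone carbon and ring A is cut. Ring A becomes a commodity aryl iodide and the chain-bearing part a succinic half ester. The forward step must stop at the ketone and distinguish one acyl group from two methyl esters. An arylmagnesium adding to an N-methoxy-N-methylamide would have to choose between amide and ester and would be too short-lived at the temperature an α-branched amide needs, so an acid chloride and an ester-tolerant arylzinc are used.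

10 to 7 and 8: the C2–C3 bond is cut. This leaves a linear C42 acid whose α-carbon is the future C3. The forward step is a monoalkylation of that α-carbon in which substitution at bromine must outrun attack at the ester carbonyl of 8.

7 to 6 to 4: in the backward sense one carbon is added, between the carboxyl carbon and a hydroxymethyl and then a methyl group. This connects the acid to the methyl ketone that oxidative cleavage of a polyprenol delivers. The forward steps must functionalise the methyl side of the ketone selectively and then excise that carbon.

4 to 2 (through 3) to 1: the C2=C3 alkene of 1 is restored. 1 is the inexpensive all-E polyprenol with at least eight units, and its first unit is sacrificed so that C4 of 1 becomes C3 of ring B and C3 of 1 becomes C4. The forward step must oxidise one alkene out of nine; the allylic hydroxyl provides the direction.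

## Other disconnections considered

Alternative 1: The cut is through both bonds that join ring B to ring A, C1–C8a and C4–C4a. In the forward key step, fluoride (CsF, MeCN) would release the aryne from A3 (2-(trimethylsilyl)phenyl triflate), which would add across C2 and C5 of the furan A2 (3-methyl-4-octaprenylfuran). The [4+2] cycloaddition would give the oxygen-bridged A1 (2-methyl-3-octaprenyl-1,4-dihydro-1,4-epoxynaphthalene, racemic).
- In its favour: two bonds and ring B form in one concerted step with no equilibrium; the aryne is symmetric, so regiochemistry does not arise; the C2 methyl and the chain would both be carbons of 1, so no ester-to-methyl reduction is needed.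
- Against it here: a 3,4-disubstituted furan carrying a C40 chain is the least accessible furan pattern and would cost several steps from 1. The aryne is an indiscriminate electrophile that can undergo ene and [2+2] reactions with the eight trisubstituted alkenes, and the remedy (excess diene) spends the valuable component A2. A1 also has C1 and C4 at the ether level, so the bridge would have to be opened, most simply by acid next to the 2'-alkene, and the ring then oxidised to the quinone.
- Comparison: on mechanism the cycloaddition is the equal of the chosen closure, or better in directness. On structure the chosen plan is better, because C1 and C4 arrive as oxygenated aromatic carbons and methoxide does not touch the polyene. On step economy the two are about equal after the ring-forming step (about three steps against four), and the alternative is likely longer before it.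

Alternative 2: The cut is the C2–C3 bond. In the forward key step the bis(trimethylsilyl enol ether) A5, made from the diketone A4 (1-[2-(octaprenylacetyl)phenyl]propan-1-one), would be oxidised at constant current (carbon anode, LiClO4, MeCN/CH2Cl2, 2,6-lutidine). One oxidised enol ether carbon would be captured by the other to give A6 (2-methyl-3-octaprenyl-2,3-dihydronaphthalene-1,4-dione, cis/trans mixture), whose enolisation and aerobic oxidation would lead to 20.
- In its favour: the C2 methyl is present from the start as a propanoyl group, so the three redox steps spent here on the ester are saved. A6 is already at the hydroquinone oxidation level, and A4 could be reached from 7, so the same degradation of 1 serves.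
- Against it here: the anode would have to discriminate between two silyl enol ethers and eight trisubstituted alkenes. A 1,2-diacylbenzene such as A4 tends to undergo intramolecular aldol closure when enolised, which makes A5 hard to prepare. An intramolecular anodic coupling of two enol ethers to a six-membered 1,4-diketone has no close counterpart on this substrate class.
- Comparison: on structure the two plans are equal, since both place the chain on an sp3 C3 derived from 7. On step economy the alternative is the better one, by roughly two to three steps. On mechanism the chosen plan is safer, since it relies on a thermodynamic funnel with direct analogy rather than on an electrode selectivity that cannot be predicted with confidence.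

Alternative 3: The cut is the C3–C4 bond, with C1–C2 made one step earlier by carbonyl addition. The alkenyllithium A10 would add to one carbonyl of benzocyclobutenedione A9 to give the carbinol A7. On heating A7 in toluene or xylene the four-membered ring would open electrocyclically, and the ketene carbon so unveiled (C4) would bond to the alkene carbon C3 in a six-electron closure. Tautomerisation would give menaquinol-8 A8, and air would then give 20.
- In its favour: neutral thermal conditions that spare the polyene; regiochemistry fixed by the alkenyl unit; methyl and chain both carbons of 1; only one trivial oxidation after the ring-forming step, against four steps in the chosen plan, which is a clear advantage.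
- Against it here: A9 is a costly multi-step reagent. A10 needs a regiodefined trisubstituted alkenyl halide in which the alkene of 1 has been moved to the C3=C4 position; kinetic enol derivatives of 4 would place the double bond on the wrong, terminal side.
- Comparison: on mechanism the pericyclic cascade is the equal of the chosen closure in reliability. On structure both fix the C2/C3 pattern unambiguously. On overall step economy the gain after the key step is likely consumed by the two fragment syntheses, so the total is about equal, while the chosen plan uses only commodity partners.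

Key step: step 7

## Route

Step 1
Reactants: 1 solanesol (all-E nonaprenol)
Product: 2 rac-(2R*,3R*)-2,3-epoxysolanesol
Conditions: VO(acac)2 (2 mol%), tBuOOH (1.3 equiv, decane), toluene, 0 °C → rt
Reagents that add atoms: tert-butyl hydroperoxide, CC(C)(C)OO
Why: Hydroxyl-directed vanadium-catalysed epoxidation: the allylic alkoxide binds the metal alkylperoxide, so only the 2,3-alkene should react and the eight remote alkenes stay intact. Syn addition to the E alkene sets the two new centres as the racemic trans epoxide; both are erased in step 2.

Step 2
Reactants: 2 rac-(2R*,3R*)-2,3-epoxysolanesol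
Product: 4 octaprenylacetone (all-E C43 methyl ketone), via triol 3 (not isolated)
Conditions: H5IO6 (2.5 equiv), THF/H2O (5:1), 0 °C → rt
Reagents that add atoms: water, O
Why: Periodic acid opens the epoxide to the 1,2,3-triol and then cleaves both glycol C–C bonds (Malaprade cleavage), leaving the former C3 as a methyl ketone. The same reagent is routinely used to cut epoxides on polyprenyl chains without cyclising them.

Step 3
Reactants: 4 octaprenylacetone
Product: 6 1-hydroxy-octaprenylacetone (α-ketol), via sodium enolate 5 (not isolated)
Conditions: NaN(SiMe3)2 (1.1 equiv), THF, −78 °C; then (±)-trans-3-phenyl-2-(phenylsulfonyl)oxaziridine (1.3 equiv), −78 °C; aq. NH4Cl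
Reagents that add atoms: trans-3-phenyl-2-(phenylsulfonyl)oxaziridine, O=S(=O)(N1OC1c1ccccc1)c1ccccc1
Why: Kinetic deprotonation by a hindered amide base at −78 °C should take a methyl proton, and the enolate is then hydroxylated by the N-sulfonyloxaziridine (enolate oxidation). The oxidant is inert towards isolated trisubstituted alkenes.

Step 4
Reactants: 6 1-hydroxy-octaprenylacetone
Product: 7 octaprenylacetic acid (all-E C42 acid)
Conditions: H5IO6 (1.5 equiv), THF/H2O (4:1), 0 °C → rt
Reagents that add atoms: water, O
Why: Periodate cleavage of an α-ketol through its ketone hydrate gives the carboxylic acid and formaldehyde; no alkene is involved.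

Step 5
Reactants: 7 octaprenylacetic acid; 8 methyl bromoacetate
Product: 10 4-methoxy-4-oxo-2-(octaprenyl)butanoic acid (racemic), via dilithium enediolate 9 (not isolated)
Conditions: LiN(iPr)2 (2.2 equiv, commercial solution), THF/DMPU, −78 → 0 °C; then 8 (1.2 equiv), −78 → −20 °C; 1 M HCl to pH 3
Reagents that add atoms: none
Why: Alkylation of a carboxylic acid dianion with a reactive α-halo ester: substitution at the C–Br carbon should outrun attack on the ester carbonyl at −78 °C. It gives directly the half ester with the free acid on the branched carbon; the new centre is racemic and is lost in step 7.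

Step 6
Reactants: 10 4-methoxy-4-oxo-2-(octaprenyl)butanoic acid; 11 methyl 2-iodobenzoate
Product: 14 methyl 2-[4-methoxy-4-oxo-2-(octaprenyl)butanoyl]benzoate (racemic), via acid chloride 12 (not isolated), via arylzinc iodide 13 (not isolated)
Conditions: 10, Me2C=C(Cl)NMe2 (1.2 equiv), CH2Cl2, 0 °C → rt, evaporate; 11, Zn dust, LiCl, THF, 25 °C (second flask); combine, Pd(PPh3)4 (5 mol%), THF, 0 °C → rt
Reagents that add atoms: none
Why: The α-chloroenamine makes the acid chloride under neutral conditions, so no HCl is present to add to the alkenes, and zinc insertion gives an arylzinc that tolerates its own ortho ester. Negishi acylation (oxidative addition of zerovalent palladium into the C–Cl bond, transmetalation, reductive elimination) stops at the ketone and leaves both methyl esters untouched.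

Step 7
Reactants: 14 methyl 2-[4-methoxy-4-oxo-2-(octaprenyl)butanoyl]benzoate
Product: 15 methyl 1,4-dihydroxy-3-octaprenyl-2-naphthoate
Conditions: NaOMe (4 equiv), MeOH/THF (1:3, degassed), Ar, 65 °C; then AcOH (degassed), 0 °C
Reagents that add atoms: none
Why: Methoxide deprotonates both α-positions reversibly, and the ester enolate at C2 adds to the aromatic ester carbonyl C1 with loss of methoxide, which forms the C1–C2 bond and closes ring B. The closest known reaction is the Dieckmann (intramolecular Claisen) condensation of o-succinylbenzoate diesters to 1,4-dihydroxy-2-naphthoates, the laboratory counterpart of the enzymatic closure. Ring B closes in the 6-(enolexo)-exo-trig mode, which the Baldwin rules for enolates allow. The first-formed 1,4-diketo ester loses two protons to give the naphthalene-1,4-diolate, and this aromatisation with salt formation makes the closure irreversible. No stereocentre is created, and the racemic centre at C3 becomes sp2. The selectivity needed is C2 against C3: the more acidic ketone α-carbon C3 can close a five-membered indane-1,3-dione and the ketone enolate oxygen can close enol lactones, but none of these can aromatise, the indanedione has a quaternary carbon and is reopened by methoxide (retro-Claisen), so all reversible channels should drain into 15. The chain sits on the sp3 carbon C3 and its 2'E alkene has no base-mediated path into conjugation, so the geometry taken from 1 is kept. THF keeps the lipophilic substrate in solution, and exclusion of oxygen protects the electron-rich diolate until the quench.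

Step 8
Reactants: 15 methyl 1,4-dihydroxy-3-octaprenyl-2-naphthoate
Product: 16 methyl 1,4-dimethoxy-3-octaprenyl-2-naphthoate
Conditions: Me2SO4 (3 equiv), K2CO3 (4 equiv), acetone, Ar, reflux
Reagents that add atoms: dimethyl sulfate, COS(=O)(=O)OC
Why: Williamson O-methylation of both phenoxides; C2 and C3 are fully substituted, which leaves oxygen as the productive site. Reflux with excess reagent overcomes the hydrogen bond between the C1 hydroxyl and the ester.

Step 9
Reactants: 16 methyl 1,4-dimethoxy-3-octaprenyl-2-naphthoate
Product: 17 (1,4-dimethoxy-3-octaprenylnaphthalen-2-yl)methanol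
Conditions: LiAlH4 (1.5 equiv), THF, 0 °C → rt; then H2O, 15% aq. NaOH
Reagents that add atoms: none
Why: Hydride reduction of the aryl ester to the benzylic alcohol; aryl methyl ethers and isolated alkenes are inert to LiAlH4.

Step 10
Reactants: 17 (1,4-dimethoxy-3-octaprenylnaphthalen-2-yl)methanol
Product: 19 1,4-dimethoxy-2-methyl-3-octaprenylnaphthalene, via mesylate 18 (not isolated)
Conditions: MsCl (1.3 equiv), Et3N (1.6 equiv), THF, −20 °C; filter; then LiBEt3H (3 equiv), THF, −20 → 0 °C
Reagents that add atoms: none
Why: Sulfonylation of the primary benzylic alcohol followed by SN2 displacement with the strongly nucleophilic hydride LiBEt3H. Low temperature and an aprotic medium are chosen so that the benzylic sulfonate is reduced before it can ionise next to the 2'-alkene.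

Step 11
Reactants: 19 1,4-dimethoxy-2-methyl-3-octaprenylnaphthalene
Product: 20 menaquinone-8
Conditions: (NH4)2Ce(NO3)6 (2.5 equiv), MeCN/CH2Cl2/H2O, 0 °C, dark
Reagents that add atoms: water, O
Why: Oxidative demethylation of the 1,4-dimethoxynaphthalene by two one-electron oxidations with tetravalent cerium, water adding at the ipso carbons and methanol leaving. The arene is oxidised far more easily than the trisubstituted alkenes, and the reaction type is routine for polyprenylated dimethoxyarenes.

## Compound list

1 | solanesol, (2E,6E,10E,14E,18E,22E,26E,30E)-3,7,11,15,19,23,27,31,35-nonamethylhexatriaconta-2,6,10,14,18,22,26,30,34-nonaen-1-ol | CC(C)=CCC/C(C)=C/CC/C(C)=C/CC/C(C)=C/CC/C(C)=C/CC/C(C)=C/CC/C(C)=C/CC/C(C)=C/CC/C(C)=C/CO | starting material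
2 | rac-(2R*,3R*)-2,3-epoxysolanesol (trans epoxide; one enantiomer drawn) | CC(C)=CCC/C(C)=C/CC/C(C)=C/CC/C(C)=C/CC/C(C)=C/CC/C(C)=C/CC/C(C)=C/CC/C(C)=C/CC[C@@]1(C)O[C@@H]1CO | intermediate
3 | rac-(2R*,3S*)-2,3-dihydrosolanesol-1,2,3-triol (one enantiomer drawn) | CC(C)=CCC/C(C)=C/CC/C(C)=C/CC/C(C)=C/CC/C(C)=C/CC/C(C)=C/CC/C(C)=C/CC/C(C)=C/CC[C@](C)(O)[C@H](O)CO | intermediate (not isolated)
4 | octaprenylacetone, (5E,9E,13E,17E,21E,25E,29E)-6,10,14,18,22,26,30,34-octamethylpentatriaconta-5,9,13,17,21,25,29,33-octaen-2-one | CC(C)=CCC/C(C)=C/CC/C(C)=C/CC/C(C)=C/CC/C(C)=C/CC/C(C)=C/CC/C(C)=C/CC/C(C)=C/CCC(C)=O | intermediate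
5 | sodium enolate of 4 at the methyl side (sodium 1-en-2-olate) | CC(C)=CCC/C(C)=C/CC/C(C)=C/CC/C(C)=C/CC/C(C)=C/CC/C(C)=C/CC/C(C)=C/CC/C(C)=C/CCC(=C)[O-].[Na+] | intermediate (not isolated)
6 | 1-hydroxy-octaprenylacetone (1-hydroxy derivative of 4) | CC(C)=CCC/C(C)=C/CC/C(C)=C/CC/C(C)=C/CC/C(C)=C/CC/C(C)=C/CC/C(C)=C/CC/C(C)=C/CCC(=O)CO | intermediate
7 | octaprenylacetic acid, (4E,8E,12E,16E,20E,24E,28E)-5,9,13,17,21,25,29,33-octamethyltetratriaconta-4,8,12,16,20,24,28,32-octaenoic acid | CC(C)=CCC/C(C)=C/CC/C(C)=C/CC/C(C)=C/CC/C(C)=C/CC/C(C)=C/CC/C(C)=C/CC/C(C)=C/CCC(=O)O | intermediate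
8 | methyl bromoacetate | COC(=O)CBr | starting material
9 | dilithium enediolate of 7 | CC(C)=CCC/C(C)=C/CC/C(C)=C/CC/C(C)=C/CC/C(C)=C/CC/C(C)=C/CC/C(C)=C/CC/C(C)=C/CC=C([O-])[O-].[Li+].[Li+] | intermediate (not isolated)
10 | 4-methoxy-4-oxo-2-(octaprenyl)butanoic acid (racemic) | CC(C)=CCC/C(C)=C/CC/C(C)=C/CC/C(C)=C/CC/C(C)=C/CC/C(C)=C/CC/C(C)=C/CC/C(C)=C/CC(CC(=O)OC)C(=O)O | intermediate
11 | methyl 2-iodobenzoate | COC(=O)c1ccccc1I | starting material
12 | methyl 4-chloro-4-oxo-3-(octaprenyl)butanoate (racemic) | CC(C)=CCC/C(C)=C/CC/C(C)=C/CC/C(C)=C/CC/C(C)=C/CC/C(C)=C/CC/C(C)=C/CC/C(C)=C/CC(CC(=O)OC)C(Cl)=O | intermediate (not isolated)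
13 | [2-(methoxycarbonyl)phenyl]zinc iodide | COC(=O)c1ccccc1[Zn]I | intermediate (not isolated)
14 | methyl 2-[4-methoxy-4-oxo-2-(octaprenyl)butanoyl]benzoate (racemic) | CC(C)=CCC/C(C)=C/CC/C(C)=C/CC/C(C)=C/CC/C(C)=C/CC/C(C)=C/CC/C(C)=C/CC/C(C)=C/CC(CC(=O)OC)C(=O)c1ccccc1C(=O)OC | intermediate
15 | methyl 1,4-dihydroxy-3-octaprenyl-2-naphthoate | CC(C)=CCC/C(C)=C/CC/C(C)=C/CC/C(C)=C/CC/C(C)=C/CC/C(C)=C/CC/C(C)=C/CC/C(C)=C/Cc1c(C(=O)OC)c(O)c2ccccc2c1O | intermediate
16 | methyl 1,4-dimethoxy-3-octaprenyl-2-naphthoate | CC(C)=CCC/C(C)=C/CC/C(C)=C/CC/C(C)=C/CC/C(C)=C/CC/C(C)=C/CC/C(C)=C/CC/C(C)=C/Cc1c(C(=O)OC)c(OC)c2ccccc2c1OC | intermediate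
17 | (1,4-dimethoxy-3-octaprenylnaphthalen-2-yl)methanol | CC(C)=CCC/C(C)=C/CC/C(C)=C/CC/C(C)=C/CC/C(C)=C/CC/C(C)=C/CC/C(C)=C/CC/C(C)=C/Cc1c(CO)c(OC)c2ccccc2c1OC | intermediate
18 | (1,4-dimethoxy-3-octaprenylnaphthalen-2-yl)methyl methanesulfonate | CC(C)=CCC/C(C)=C/CC/C(C)=C/CC/C(C)=C/CC/C(C)=C/CC/C(C)=C/CC/C(C)=C/CC/C(C)=C/Cc1c(COS(C)(=O)=O)c(OC)c2ccccc2c1OC | intermediate (not isolated)
19 | 1,4-dimethoxy-2-methyl-3-octaprenylnaphthalene | CC(C)=CCC/C(C)=C/CC/C(C)=C/CC/C(C)=C/CC/C(C)=C/CC/C(C)=C/CC/C(C)=C/CC/C(C)=C/Cc1c(C)c(OC)c2ccccc2c1OC | intermediate
20 | menaquinone-8, 2-methyl-3-octaprenylnaphthalene-1,4-dione | CC(C)=CCC/C(C)=C/CC/C(C)=C/CC/C(C)=C/CC/C(C)=C/CC/C(C)=C/CC/C(C)=C/CC/C(C)=C/CC1=C(C)C(=O)c2ccccc2C1=O | target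

## Step count and least certain steps

Total step count: 11. Longest linear sequence: 11 steps (1 to 20); 8 and 11 are bought, and 13 is made in the flask of step 6.

Step 7 (key step). The material may rest in the reversible five-membered reservoirs (indanedione, enol lactones) while slow irreversible side processes consume it: ester hydrolysis by adventitious hydroxide gives carboxylates that cannot condense, and aerobic oxidation attacks the diolate. Fallback: set out from 14 and close the five-membered ring on purpose under aprotic, kinetic conditions (LiN(SiMe3)2, THF, −78 → 0 °C). This gives methyl 2-[1,3-dioxo-2-(octaprenyl)indan-2-yl]acetate F1, a neutral, air-stable compound with no acidic proton between the ketones that can be purified free of acid and hydroxide. In a separate operation F1 is ring-expanded with NaOMe in degassed MeOH/THF (retro-Claisen to the enolate of 14, then the six-membered Claisen closure), the known acyl-migration route from 2,2-disubstituted indane-1,3-dione-2-acetates to 1,4-dihydroxy-2-naphthoates. The route is rejoined at 15.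

Step 5. Proton transfer from the α-bromo ester to the very basic enediolate, acylation at the ester carbonyl of 8 instead of substitution at bromine, and incomplete double deprotonation of an aggregated C42 lithium carboxylate are the likely failures. Fallback: set out from 7 and esterify with allyl bromide and K2CO3 in DMF to allyl octaprenylacetate F2. Alkylate its ester enolate (LiN(iPr)2, THF, −78 °C, then 8) to 1-allyl 4-methyl 2-(octaprenyl)succinate F3. Remove the allyl group under neutral conditions (Pd(PPh3)4 cat., morpholine, THF, rt); the route is rejoined at 10.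

Step 6. The acid chloride may be lost by cyclisation onto its neighbouring ester (anhydride formation with loss of chloromethane) or by ketene formation, and transmetalation of the ortho-substituted arylzinc may be slow enough for decarbonylation to intervene. Fallback: set out from 10 and prepare the thioester S-ethyl 4-methoxy-4-oxo-2-(octaprenyl)butanethioate F4 (EtSH, N-(3-dimethylaminopropyl)-N'-ethylcarbodiimide hydrochloride, DMAP cat., CH2Cl2). Couple F4 with 13 in a Fukuyama coupling (PdCl2(PPh3)2 cat., THF/toluene, rt), which needs no acid chloride; the route is rejoined at 14.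

Step 3. Deprotonation may partly occur at the internal methylene, and the enolate may add to the sulfonimine by-product instead of being oxidised. Fallback: set out from 4 and use the haloform reaction (NaOBr from Br2 and NaOH, dioxane/H2O, 0 °C). Exhaustive bromination through the enolate occurs only on the methyl group, and hydroxide then cleaves the tribromomethyl ketone; the strongly alkaline medium keeps the concentration of electrophilic bromine low enough to spare the alkenes in this known reaction of unsaturated methyl ketones. The route is rejoined at 7 and no new compound is isolated.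

Step 10. The electron-rich benzylic sulfonate may ionise before hydride arrives, and the cation may be captured by the 2'-alkene (cyclisation) or by chloride. Fallback: set out from 17 and oxidise with MnO2 in CH2Cl2 to 1,4-dimethoxy-3-octaprenyl-2-naphthaldehyde F5. Condense with TsNHNH2 in EtOH to the (E)-tosylhydrazone F6, and reduce F6 with catecholborane in CHCl3 at 0 °C followed by NaOAc·3H2O at reflux (tosylhydrazone deoxygenation, which passes through a diazene and never through a benzylic cation). The route is rejoined at 19.

## Further compounds

F1 | step 7 | methyl 2-[1,3-dioxo-2-(octaprenyl)indan-2-yl]acetate | CC(C)=CCC/C(C)=C/CC/C(C)=C/CC/C(C)=C/CC/C(C)=C/CC/C(C)=C/CC/C(C)=C/CC/C(C)=C/CC1(CC(=O)OC)C(=O)c2ccccc2C1=O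
F2 | step 5 | allyl octaprenylacetate (allyl ester of 7) | CC(C)=CCC/C(C)=C/CC/C(C)=C/CC/C(C)=C/CC/C(C)=C/CC/C(C)=C/CC/C(C)=C/CC/C(C)=C/CCC(=O)OCC=C
F3 | step 5 | 1-allyl 4-methyl 2-(octaprenyl)succinate (racemic) | CC(C)=CCC/C(C)=C/CC/C(C)=C/CC/C(C)=C/CC/C(C)=C/CC/C(C)=C/CC/C(C)=C/CC/C(C)=C/CC(CC(=O)OC)C(=O)OCC=C
F4 | step 6 | S-ethyl 4-methoxy-4-oxo-2-(octaprenyl)butanethioate (racemic) | CC(C)=CCC/C(C)=C/CC/C(C)=C/CC/C(C)=C/CC/C(C)=C/CC/C(C)=C/CC/C(C)=C/CC/C(C)=C/CC(CC(=O)OC)C(=O)SCC
F0 | step 3 | none | none
F5 | step 10 | 1,4-dimethoxy-3-octaprenyl-2-naphthaldehyde | CC(C)=CCC/C(C)=C/CC/C(C)=C/CC/C(C)=C/CC/C(C)=C/CC/C(C)=C/CC/C(C)=C/CC/C(C)=C/Cc1c(C=O)c(OC)c2ccccc2c1OC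
F6 | step 10 | (E)-N'-[(1,4-dimethoxy-3-octaprenylnaphthalen-2-yl)methylidene]-4-methylbenzenesulfonohydrazide | CC(C)=CCC/C(C)=C/CC/C(C)=C/CC/C(C)=C/CC/C(C)=C/CC/C(C)=C/CC/C(C)=C/CC/C(C)=C/Cc1c(/C=N/NS(=O)(=O)c3ccc(C)cc3)c(OC)c2ccccc2c1OC
A1 | alternative 1 | 2-methyl-3-octaprenyl-1,4-dihydro-1,4-epoxynaphthalene (racemic) | CC(C)=CCC/C(C)=C/CC/C(C)=C/CC/C(C)=C/CC/C(C)=C/CC/C(C)=C/CC/C(C)=C/CC/C(C)=C/CC1=C(C)C2OC1c1ccccc12
A2 | alternative 1 | 3-methyl-4-octaprenylfuran | CC(C)=CCC/C(C)=C/CC/C(C)=C/CC/C(C)=C/CC/C(C)=C/CC/C(C)=C/CC/C(C)=C/CC/C(C)=C/Cc1cocc1C
A3 | alternative 1 | 2-(trimethylsilyl)phenyl trifluoromethanesulfonate | C[Si](C)(C)c1ccccc1OS(=O)(=O)C(F)(F)F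
A4 | alternative 2 | 1-[2-(octaprenylacetyl)phenyl]propan-1-one | CC(C)=CCC/C(C)=C/CC/C(C)=C/CC/C(C)=C/CC/C(C)=C/CC/C(C)=C/CC/C(C)=C/CC/C(C)=C/CCC(=O)c1ccccc1C(=O)CC
A5 | alternative 2 | bis(trimethylsilyl enol ether) of A4 (Z,Z) | CC(C)=CCC/C(C)=C/CC/C(C)=C/CC/C(C)=C/CC/C(C)=C/CC/C(C)=C/CC/C(C)=C/CC/C(C)=C/C/C=C(\O[Si](C)(C)C)c1ccccc1/C(=C/C)O[Si](C)(C)C
A6 | alternative 2 | 2-methyl-3-octaprenyl-2,3-dihydronaphthalene-1,4-dione (cis/trans mixture) | CC(C)=CCC/C(C)=C/CC/C(C)=C/CC/C(C)=C/CC/C(C)=C/CC/C(C)=C/CC/C(C)=C/CC/C(C)=C/CC1C(C)C(=O)c2ccccc2C1=O
A7 | alternative 3 | 2-hydroxy-2-[(E)-1-methyl-2-(octaprenyl)vinyl]benzocyclobutenone (racemic) | CC(C)=CCC/C(C)=C/CC/C(C)=C/CC/C(C)=C/CC/C(C)=C/CC/C(C)=C/CC/C(C)=C/CC/C(C)=C/C/C=C(\C)C1(O)C(=O)c2ccccc21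
A8 | alternative 3 | menaquinol-8, 2-methyl-3-octaprenylnaphthalene-1,4-diol | CC(C)=CCC/C(C)=C/CC/C(C)=C/CC/C(C)=C/CC/C(C)=C/CC/C(C)=C/CC/C(C)=C/CC/C(C)=C/Cc1c(C)c(O)c2ccccc2c1O
A9 | alternative 3 | benzocyclobutenedione | O=C1C(=O)c2ccccc12
A10 | alternative 3 | (Z)-[1-methyl-2-(octaprenyl)vinyl]lithium | CC(C)=CCC/C(C)=C/CC/C(C)=C/CC/C(C)=C/CC/C(C)=C/CC/C(C)=C/CC/C(C)=C/CC/C(C)=C/C/C=C(\C)[Li]
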